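**Plan**

1. Each benzyl ring is numbered C1 (CH2N), C2, C3, C6 (Br), C4, C5 (OH). The retrosynthesis first ties O4 and O5 of each ring into a 1,4-dioxane ring through a CH2CH2 bridge, then cuts each benzene ring at C2–C3, C4–C5 and C6–C1.
2. This leaves three two-carbon bromoalkyne units per ring: C1–C2 from a bromopropargyl arm of the urea, and C3–C4 plus C5–C6 from one O-tethered bis(bromo ynol ether), whose tether fixes C4–C5 as the first bond formed.
3. The urea C–N bonds go back to propargylamine and 1,1'-carbonyldiimidazole; the ynol ether C–O bonds go back to ethylene glycol and two molecules of trichloroethylene.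
4. Forward: both acyclic partners are built in two steps each; a ruthenium-catalysed [2+2+2] cycloaddition on each arm closes first the dioxane ring and then the benzene ring; BBr3 finally removes the two CH2CH2 bridges.
5. Stereochemistry: the target is achiral and has no stereocentre, so none has to be set.

Key step: step 5

Remark: the bromo ynol ether diyne is assumed to tolerate handling only as a cold, dilute, acid-free solution, so it is prepared immediately before the cycloaddition and never concentrated to dryness.

**Route**

Step 1
Reactants: 1 ethylene glycol; 2 trichloroethylene (2.6 equiv)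
Product: 4 1,2-bis{[(E)-1,2-dichloroethenyl]oxy}ethane, via dichloroacetylene 3 (not isolated)
Conditions: KH (2.4 equiv), THF, 0 °C; then 2 (2.6 equiv), −50 °C to rt
Reagents that add atoms: none
Why: This is the dichlorovinyl ether synthesis from an alkoxide and trichloroethylene, in which base strips HCl from 2 to give dichloroacetylene 3 and each of the two potassium alkoxide ends of the diol adds to one molecule of it with anti protonation to give the E vinyl ether, so that two molecules of 2 are taken up per diol; excess 2 at low temperature should let the second alkoxide meet 3 before it can attack the first vinyl ether intramolecularly.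

Step 2
Reactants: 4 1,2-bis{[(E)-1,2-dichloroethenyl]oxy}ethane
Product: 7 1,2-bis(bromoethynyloxy)ethane, via bis(chloroethynyl) ether 5 (not isolated), via dilithium bis(acetylide) 6 (not isolated)
Conditions: n-BuLi (4.2 equiv), THF, −78 to −40 °C; NBS (2.4 equiv), −78 °C; cold aq. NaHCO3, plug of basic Al2O3; solvent swapped to ClCH2CH2Cl below 0 °C, used at once
Reagents that add atoms: N-bromosuccinimide, O=C1CCC(=O)N1Br
Why: Dehydrochlorination by n-BuLi to chloroalkyne 5 and chlorine–lithium exchange to acetylide 6 is the standard passage from dichlorovinyl ethers to metalated ynol ethers, and electrophilic bromination of a lithium acetylide with NBS is the usual way to a 1-bromoalkyne; the cold, non-acidic work-up should spare the product from hydration and retro-ene cleavage.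

Step 3
Reactants: 8 propargylamine (2.1 equiv); 9 1,1'-carbonyldiimidazole
Product: 11 N,N'-di(prop-2-ynyl)urea, via N-(prop-2-ynyl)imidazole-1-carboxamide 10 (not isolated)
Conditions: THF, 0 °C to 50 °C
Reagents that add atoms: none
Why: Symmetrical urea formation by twofold nucleophilic acyl substitution on 9, the first amine giving carbamoylimidazole 10 and the second displacing the remaining imidazole, while the terminal alkynes stay inert.

Step 4
Reactants: 11 N,N'-di(prop-2-ynyl)urea
Product: 12 N,N'-bis(3-bromoprop-2-ynyl)urea
Conditions: NBS (2.3 equiv), AgNO3 (0.15 equiv), acetone, rt, dark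
Reagents that add atoms: N-bromosuccinimide, O=C1CCC(=O)N1Br
Why: Silver-catalysed electrophilic bromination of terminal alkynes with NBS is routine for N-acylated propargylamines, and at room temperature without base the urea should neither cyclise onto the alkyne nor stay N-brominated after a thiosulfate wash.

Step 5
Reactants: 7 1,2-bis(bromoethynyloxy)ethane (3 equiv); 12 N,N'-bis(3-bromoprop-2-ynyl)urea
Product: 14 N,N'-bis[(5,7,8-tribromo-2,3-dihydro-1,4-benzodioxin-6-yl)methyl]urea, via mono-annulated urea 13 (not isolated)
Conditions: Cp*RuCl(cod) (10 mol %), ClCH2CH2Cl, rt, Ar; 7 added over 6 h by syringe pump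
Reagents that add atoms: none
Why: Proposed new method: the Cp*RuCl fragment (divalent ruthenium) freed from Cp*RuCl(cod) should bind both ynol ether alkynes of 7 and couple them oxidatively at the oxygen-bearing carbons, which forms C4–C5 and closes the 1,4-dioxane ring as a six-membered ring fused to a ruthenacyclopentadiene of tetravalent ruthenium that carries bromine on both metal-bound carbons. A bromopropargyl arm of 12 then inserts and reductive elimination forms C2–C3 and C6–C1, so the benzene ring closes in a metal-templated [2+2+2] mode, and the second arm repeats the cycle through mono-adduct 13. The closest known reaction type is the Cp*RuCl(cod)-catalysed [2+2+2] cycloaddition of halogen-terminated diynes with monoalkynes to halobenzenes, which leaves C(sp)–halogen bonds intact; new here are the ynol ether tether and the fully substituted tribromo ring. No stereocentre is formed. Regiochemistry does not arise, because 7 is symmetric and either orientation of the arm gives the same ring. The step needs cross-cyclotrimerisation to outrun self-trimerisation of 7 and insertion into C–Br bonds: the tether makes the first coupling intramolecular, slow addition keeps free 7 scarce beside the arms of 12, and room temperature avoids retro-ene loss of ketene from the ynol ethers.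

Step 6
Reactants: 14 N,N'-bis[(5,7,8-tribromo-2,3-dihydro-1,4-benzodioxin-6-yl)methyl]urea
Product: 15 N,N'-bis(2,3,6-tribromo-4,5-dihydroxybenzyl)urea
Conditions: BBr3 (10 equiv), CH2Cl2, −78 °C to rt; then H2O, 0 °C
Reagents that add atoms: none
Why: Lewis-acid dealkylation of aryl alkyl ethers, in which BBr3 binds each ring oxygen and bromide opens both O–CH2 bonds of each dioxane by SN2, releasing the bridge as 1,2-dibromoethane and leaving catechol borates that water hydrolyses; the aryl bromides are inert and the urea should only tie up extra BBr3.

**Compound list**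

1 | ethylene glycol | OCCO | starting material
2 | trichloroethylene | ClC=C(Cl)Cl | starting material
3 | dichloroacetylene | ClC#CCl | intermediate
4 | 1,2-bis{[(E)-1,2-dichloroethenyl]oxy}ethane | Cl/C=C(/Cl)OCCO/C(Cl)=C\Cl | intermediate
5 | 1,2-bis(chloroethynyloxy)ethane | ClC#COCCOC#CCl | intermediate
6 | dilithium bis(acetylide) of 1,2-bis(ethynyloxy)ethane | [Li]C#COCCOC#C[Li] | intermediate
7 | 1,2-bis(bromoethynyloxy)ethane | BrC#COCCOC#CBr | intermediate
8 | propargylamine | C#CCN | starting material
9 | 1,1'-carbonyldiimidazole | O=C(n1ccnc1)n1ccnc1 | starting material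
10 | N-(prop-2-ynyl)imidazole-1-carboxamide | O=C(NCC#C)n1ccnc1 | intermediate
11 | N,N'-di(prop-2-ynyl)urea | O=C(NCC#C)NCC#C | intermediate
12 | N,N'-bis(3-bromoprop-2-ynyl)urea | O=C(NCC#CBr)NCC#CBr | intermediate
13 | N-(3-bromoprop-2-ynyl)-N'-[(5,7,8-tribromo-2,3-dihydro-1,4-benzodioxin-6-yl)methyl]urea | O=C(NCC#CBr)NCc1c(Br)c2OCCOc2c(Br)c1Br | intermediate
14 | N,N'-bis[(5,7,8-tribromo-2,3-dihydro-1,4-benzodioxin-6-yl)methyl]urea | O=C(NCc1c(Br)c2OCCOc2c(Br)c1Br)NCc1c(Br)c2OCCOc2c(Br)c1Br | intermediate
15 | N,N'-bis(2,3,6-tribromo-4,5-dihydroxybenzyl)urea | O=C(NCc1c(Br)c(O)c(O)c(Br)c1Br)NCc1c(Br)c(O)c(O)c(Br)c1Br | target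

**Summary**

Total step count: 6. Longest linear sequence: 4 steps (steps 1, 2, 5, 6, or equally steps 3, 4, 5, 6).

**Steps most likely to fail**

Step 5. The ruthenacycle formed from 7 may be intercepted by a second molecule of 7 instead of an arm of 12, the metal may insert into a C(sp)–Br bond, or the reaction may stop after the first ring because of crowding and urea coordination. The fallback uses classical arene chemistry, sets out from 9 (kept as the carbonyl source) and comes back at 15. Commercial 4-methylcatechol is brominated at its three free ring positions (Br2, AcOH) to 3,4,6-tribromo-5-methylbenzene-1,2-diol F1. Methylation (MeI, K2CO3, DMF) gives 2,3,6-tribromo-4,5-dimethoxytoluene F2, and Wohl–Ziegler bromination (NBS, AIBN, PhCF3, reflux) gives 2,3,6-tribromo-4,5-dimethoxybenzyl bromide F3. NaN3 in DMF should give 2,3,6-tribromo-4,5-dimethoxybenzyl azide F4, and Staudinger reduction (PPh3, THF–H2O) should give (2,3,6-tribromo-4,5-dimethoxyphenyl)methanamine F5. Two equivalents of F5 with 9 should give N,N'-bis(2,3,6-tribromo-4,5-dimethoxybenzyl)urea F6, and BBr3 in CH2Cl2 then cleaves the four methyl ethers to 15.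

Step 2. Oxidative coupling or over-bromination may occur when the electron-rich acetylide meets positive bromine, and the bromo ynol ether may hydrate or polymerise during work-up. The fallback sets out from 4 and comes back at 7. Acetylide 6, generated as in step 2, is quenched with Me3SiCl to 1,2-bis[(trimethylsilyl)ethynyloxy]ethane F7, a silyl ynol ether that should survive chromatography and storage. NBS with catalytic AgNO3 in dry acetone (or AgF in MeCN) then exchanges silicon for bromine immediately before step 5, so that 7 is made under neutral conditions, washed briefly and never concentrated.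

Step 6. The second SN2 opening of each bridge may stall because the electron-poor aryl oxygen binds BBr3 weakly, and forcing conditions may start to cleave the benzylic C–N bonds. The fallback sets out from 14 and comes back at 15. BBr3 is used only as far as the first cleavage of each ring (2.5 equiv, −78 to 0 °C), which should give N,N'-bis[2,3,6-tribromo-4-(2-bromoethoxy)-5-hydroxybenzyl]urea F8. It is drawn with the bromoethyl group on O4; isomers carrying it on O5 would be taken along and converge. Zinc dust in THF–AcOH at rt then removes each 2-bromoethyl group by Boord-type reductive β-elimination, leaving the free phenols without further Lewis acid.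

**Further compounds**

F1 | step 5 | 3,4,6-tribromo-5-methylbenzene-1,2-diol | Cc1c(Br)c(O)c(O)c(Br)c1Br
F2 | step 5 | 2,3,6-tribromo-4,5-dimethoxytoluene | Cc1c(Br)c(OC)c(OC)c(Br)c1Br
F3 | step 5 | 2,3,6-tribromo-4,5-dimethoxybenzyl bromide | BrCc1c(Br)c(OC)c(OC)c(Br)c1Br
F4 | step 5 | 2,3,6-tribromo-4,5-dimethoxybenzyl azide | [N-]=[N+]=NCc1c(Br)c(OC)c(OC)c(Br)c1Br
F5 | step 5 | (2,3,6-tribromo-4,5-dimethoxyphenyl)methanamine | NCc1c(Br)c(OC)c(OC)c(Br)c1Br
F6 | step 5 | N,N'-bis(2,3,6-tribromo-4,5-dimethoxybenzyl)urea | O=C(NCc1c(Br)c(OC)c(OC)c(Br)c1Br)NCc1c(Br)c(OC)c(OC)c(Br)c1Br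
F7 | step 2 | 1,2-bis[(trimethylsilyl)ethynyloxy]ethane | C[Si](C)(C)C#COCCOC#C[Si](C)(C)C
F8 | step 6 | N,N'-bis[2,3,6-tribromo-4-(2-bromoethoxy)-5-hydroxybenzyl]urea | O=C(NCc1c(Br)c(Br)c(OCCBr)c(O)c1Br)NCc1c(Br)c(Br)c(OCCBr)c(O)c1Br
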